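A small charge of free catalyst, 17 mol% on the substrate, stands in each of these flasks beside more reagent, 4.71 times as much, so the catalyst must be used repeatedly.

the same everywhere: substrate 0.15 M; free catalyst 17 mol%

| run | reagent | scavenger | remark | time |
|---|---|---|---|---|
| blue | 0.80 equiv | 1.1 equiv | run made earlier |  |
| ochre | 0.80 equiv | 1.2 equiv | run made earlier |  |
| grey | 0.80 equiv | 1.9 equiv | run made earlier |  |
| alpha | 0.800 equiv | 1.00 equiv |  | 10 h |
| gamma | 0.800 equiv | 1.30 equiv |  | 10 h |
| zeta | 0.800 equiv | 1.70 equiv |  | 10 h |

| run | time / h | substrate / % | product / % |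
|---|---|---|---|
| blue | 0.500 | 81.2 | 18.2 |
| blue | 1.33 | 56.1 | 44.4 |
| blue | 3.00 | 27.9 | 72.6 |
| blue | 8.00 | 19.9 | 79.9 |
| ochre | 2.00 | 40.6 | 59.3 |
| ochre | 4.00 | 23.3 | 76.7 |
| ochre | 5.00 | 21.1 | 78.6 |
| ochre | 8.00 | 20.4 | 80.0 |
| grey | 0.500 | 81.6 | 18.3 |
| grey | 1.33 | 55.2 | 44.4 |
| grey | 3.00 | 27.5 | 72.3 |
| grey | 8.00 | 20.3 | 79.8 |

(standard deviation of a reading: 0.3 percentage points)

- part of the substrate that has reacted at the end, alpha
- part of the substrate that has reacted at the end, gamma
- part of the substrate that has reacted at the end, zeta
- what raising the equivalents of scavenger from its lowest to its highest value here does to the part of the substrate that has reacted (changes below 5 percentage points count as none) (it rises / it falls / no change)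

I build the flask up one process at a time. With the main step alone, I treat substrate loss as pseudo-first-order, which integrates to an exponential decay. The blue reading at 1.33 h gives a rate constant of 0.435 h⁻¹, and this curve alone has 98.7% reacted by 10 h.

Then I add the reagent. The plateaus near 79.9% in blue and 80.0% in ochre suggest one equivalent of reagent per product, and reagent is the limiting reagent, since its charge is smaller than the substrate's. That lowers my number to the reagent ceiling, the equivalents of reagent read as a percentage of the substrate charged: 80.0%. The exponential reaches this ceiling at 3.70 h, well before 10 h. The real curve bends earlier than that, with ochre substrate still at 21.1% after 5.00 h, yet the blue run has levelled off by 8.00 h.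

Last comes the scavenger. Grey and blue, at 1.9 equiv and 1.1 equiv, differ in substrate at 8.00 h by 0.4 percentage points, against a scatter of 0.3 points per reading, so my number stays at the ceiling. Alpha's 1.00 equiv lies below the tested range but still exceeds the reagent.

The forecast gives 80%, 80% and 80%, with no change, holding that “the reagent is simply used up”.

The simulation gives 79.9%, 79.9% and 79.9%, which is no change.

    substrate + catalyst intermediate B → catalyst intermediate C (k = 0.00600 M⁻¹ s⁻¹)
    reagent + free catalyst → catalyst intermediate A (k = 0.320 M⁻¹ s⁻¹)
    scavenger + released group → scavenged by-product (k = 0.610 M⁻¹ s⁻¹)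
    catalyst intermediate A → released group + catalyst intermediate B (k = 0.00520 s⁻¹)
    substrate + released group ⇌ idle adduct, settled at all times (K = 4.20 M⁻¹)
    catalyst intermediate C → free catalyst + product (k = 0.0290 s⁻¹)

Alpha ends at 79.9% against a ceiling of 80.0%, with reagent at 0% of its charge and scavenger at 20% of its charge. The same reckoning on a neighbour of alpha charged with 0.320 equiv of reagent puts the ceiling at 32.0%. That flask gives 32.0% reacted at 10.0 h, with reagent at 0% of its charge, product at 32.0% and substrate at 68.0%.

(The numbers in the tables are calculated on assumed constants.)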